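Ring A is cut at the C5–C10 ring-fusion bond. The chain C6–C5–C4(CH3)(O)–C3(O)–C2 of ring A is carried as a 4-hydroxy-4-methyl-δ-lactone whose ring oxygen sits on C2, and C2 carries the Z-alkenyl unit C1=C10. An Ireland–Claisen shift of the lactone silyl ketene acetal then joins the lactone α-carbon C5 to C10 in one operation: it closes ring A, creates the C5 and C10 stereocentres (quaternary C10 included) from the C2–O stereocentre and releases C6 as a carboxylic acid. The precursor is a 6-(Z-alkenyl)-5-benzyloxy-4-hydroxy-4-methyl-δ-lactone, made by an anti glycolate aldol and a chelation-controlled acetate addition. Ring B follows by aldol condensation, the 11-hydroxy-6-ene by a singlet-oxygen ene reaction.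

Key step: step 13

Remark: eudesmane numbering is used for every intermediate (C1–C10 ring carbons, C11–C13 the hydroxyisopropyl unit, C14 the methyl on C10, C15 the methyl on C4); β is the face of C14; TBS = tert-butyldimethylsilyl, TES = triethylsilyl.
Remark: C6 of 24 and C7 of 26, 27, 33 and 34 are drawn as single epimers for definiteness; both centres become sp2 again (steps 17 and 24), so their configuration is of no consequence.
Remark: the given precursor and product structures of the key step were checked against a boat transition state and found consistent, so they are used unchanged; debenzylation is moved behind the C6/C8 oxidations so that the benzyl ether protects C3–O during them.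

Step 1
Reactants: 1 (S)-propylene oxide; 2 ethyl propiolate
Product: 3 ethyl (5S)-5-hydroxyhex-2-ynoate
Conditions: 2, n-BuLi, THF, −78 °C; BF3·OEt2; then 1, −78 °C
Reagents that add atoms: none
Why: Yamaguchi–Hirao alkynylation, in which the BF3-activated epoxide is opened at its unsubstituted carbon by the lithium acetylide, so the C8 stereocentre of 1 is carried over untouched.

Step 2
Reactants: 3 hydroxy ynoate
Product: 4 ethyl (5S)-5-(tert-butyldimethylsilyloxy)hex-2-ynoate
Conditions: TBSCl, imidazole, DMF, rt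
Reagents that add atoms: tert-butyldimethylsilyl chloride, SMILES CC(C)(C)[Si](C)(C)Cl
Why: standard silylation of a secondary alcohol under conditions mild enough for the ynoate; it prevents lactonisation after the next step.

Step 3
Reactants: 4 silylated ynoate
Product: 5 ethyl (2Z,5S)-5-(tert-butyldimethylsilyloxy)-3-methylhex-2-enoate
Conditions: Me2CuLi (from MeLi and CuI), THF, −78 °C; MeOH, −78 °C
Reagents that add atoms: lithium dimethylcuprate, SMILES [Li+].C[Cu-]C
Why: syn carbocupration of the ynoate followed by protonation of the vinylcopper at −78 °C with retention places the new CH3 (C14) and H cis, so that C9 and the ester carbon are cis (Z).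

Step 4
Reactants: 5 Z-enoate
Product: 6 (2Z,5S)-5-(tert-butyldimethylsilyloxy)-3-methylhex-2-en-1-ol
Conditions: iBu2AlH, CH2Cl2, −78 °C
Reagents that add atoms: none
Why: 1,2-reduction of the conjugated ester by the aluminium hydride, which leaves the double-bond geometry and the silyl ether alone.

Step 5
Reactants: 6 Z-allylic alcohol
Product: 7 (2Z,5S)-5-(tert-butyldimethylsilyloxy)-3-methylhex-2-enal
Conditions: MnO2, CH2Cl2, rt
Reagents that add atoms: none
Why: heterogeneous allylic oxidation under neutral conditions, chosen because it should not isomerise the Z enal.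

Step 6
Reactants: 8 (4R)-4-benzyl-1,3-oxazolidine-2-thione; 9 benzyloxyacetyl chloride
Product: 10 (4R)-4-benzyl-3-[(benzyloxy)acetyl]-1,3-oxazolidine-2-thione
Conditions: Et3N, CH2Cl2, 0 °C
Reagents that add atoms: none
Why: N-acylation of the thiocarbamate by the acid chloride gives the glycolyl imide needed for the auxiliary-controlled aldol.

Step 7
Reactants: 10 N-glycolyl oxazolidinethione; 7 Z-enal
Product: 11 (4R)-4-benzyl-3-[(2S,3S,4Z,7S)-2-(benzyloxy)-7-(tert-butyldimethylsilyloxy)-3-hydroxy-5-methyloct-4-enoyl]-1,3-oxazolidine-2-thione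
Conditions: TiCl4, iPr2NEt, CH2Cl2, −78 °C; then 7 premixed with TiCl4, −78 °C
Reagents that add atoms: none
Why: anti-selective titanium-enolate glycolate aldol of an N-glycolyl oxazolidinethione, in which the Z chlorotitanium enolate adds through an open transition state to the TiCl4-bound enal on the enolate face turned away from the auxiliary's benzyl group, fixing C3 as S and placing the new C2–OH anti to C3–OBn (C2 S).

Step 8
Reactants: 11 aldol adduct
Product: 12 (2S,3S,4Z,7S)-2-(benzyloxy)-7-(tert-butyldimethylsilyloxy)-3-hydroxy-N-methoxy-N,5-dimethyloct-4-enamide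
Conditions: MeNHOMe·HCl, imidazole, CH2Cl2, rt
Reagents that add atoms: N,O-dimethylhydroxylamine hydrochloride, SMILES CNOC.Cl
Why: aminolysis of the thiocarbonyl-activated imide releases the auxiliary and gives the Weinreb amide without touching the α-stereocentre.

Step 9
Reactants: 12 Weinreb amide
Product: 13 (2S,3S,4Z,7S)-2-(benzyloxy)-7-(tert-butyldimethylsilyloxy)-N-methoxy-N,5-dimethyl-3-(triethylsilyloxy)oct-4-enamide
Conditions: TESOTf, 2,6-lutidine, CH2Cl2, −78 °C
Reagents that add atoms: triethylsilyl triflate, SMILES CC[Si](CC)(CC)OS(=O)(=O)C(F)(F)F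
Why: silylation of the C2 hydroxyl, which makes this oxygen non-chelating so that only the C3 benzyloxy group can direct step 11.

Step 10
Reactants: 13 silylated Weinreb amide
Product: 14 (3S,4S,5Z,8S)-3-(benzyloxy)-8-(tert-butyldimethylsilyloxy)-6-methyl-4-(triethylsilyloxy)non-5-en-2-one
Conditions: MeMgBr, THF, 0 °C
Reagents that add atoms: methylmagnesium bromide, SMILES C[Mg]Br
Why: Weinreb ketone synthesis, in which the chelated tetrahedral intermediate survives until work-up so that the C15 methyl is added only once.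

Step 11
Reactants: 14 methyl ketone
Product: 15 ethyl (3S,4S,5S,6Z,9S)-4-(benzyloxy)-9-(tert-butyldimethylsilyloxy)-3-hydroxy-3,7-dimethyl-5-(triethylsilyloxy)dec-6-enoate
Conditions: EtOAc, LiN(iPr)2, THF, −78 °C; then 14 premixed with MgBr2·OEt2 in CH2Cl2, −78 °C
Reagents that add atoms: ethyl acetate, SMILES CCOC(C)=O
Why: chelation-controlled (Cram chelate) aldol addition, in which magnesium bridges the C4 carbonyl and the C3 benzyloxy oxygen and the acetate enolate attacks from the side of the chelate ring opposite to C2, giving the 4S tertiary alcohol.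

Step 12
Reactants: 15 hydroxy ester
Product: 17 (4S,5S,6S)-5-(benzyloxy)-6-[(1Z,4S)-4-(tert-butyldimethylsilyloxy)-2-methylpent-1-en-1-yl]-4-hydroxy-4-methyloxan-2-one, via dihydroxy ester 16 (not isolated)
Conditions: PPTS, EtOH, rt; then PhH, 60 °C
Reagents that add atoms: none
Why: acid-catalysed solvolysis of the secondary TES ether (the TBS ether is much slower) followed by lactonisation of the δ-hydroxy ester, with no stereocentre involved.

Step 13
Reactants: 17 δ-lactone precursor
Product: 20 (1R,2S,3S,6S)-3-(benzyloxy)-6-[(2S)-2-(tert-butyldimethylsilyloxy)propyl]-2-hydroxy-2,6-dimethylcyclohex-4-ene-1-carboxylic acid, via silyl ketene acetal 18 (not isolated), via silyl ester 19 (not isolated)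
Conditions: Me3SiCl (excess), KN(SiMe3)2 (3 equiv), THF–PhMe, −78 °C; then 80 °C; dilute aq. HCl, THF, 0 °C
Reagents that add atoms: none
Why: Ireland–Claisen rearrangement of a lactone silyl ketene acetal, the closest known reaction type being the ring contraction of alkenyl lactones to cycloalkenecarboxylic acids: with Me3SiCl present, the excess amide base first silylates C4–OH (so that no β-elimination can start from the enolate) and then traps the lactone enolate as ketene acetal 18. On warming, the conformer with the alkenyl group axial undergoes a suprafacial [3,3] shift in which C2–O breaks, C5–C10 forms and silyl ester 19 results. Ring A is closed in this concerted event by C–C bond formation between the two ends of the 1,5-diene through a boat-like six-membered array (bicyclo[2.2.2]octane-like together with the lactone ring), and the C1=C2 double bond ends up inside the new ring. C5 is controlled by the tether, because C6 must stay on the face of the allyl unit from which the ring oxygen departs, so C5 follows the C2 configuration. C10 is controlled by the Z double bond, which turns C9 toward the C3–C4 bridge and C14 toward the ester bridge and so leaves C14 cis to C6. The step needs a single boat transition state, which is secured by the ring constraint (a chair is out of reach), by the C2 configuration (alkenyl trans to C3–OBn, cis to C4–O) and by the geometric purity of the alkene; C3 and C4 are spectators.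

Step 14
Reactants: 20 ring A acid
Product: 21 [(1S,2S,3S,6S)-3-(benzyloxy)-6-[(2S)-2-(tert-butyldimethylsilyloxy)propyl]-2-hydroxy-2,6-dimethylcyclohex-4-en-1-yl]methanol
Conditions: LiAlH4, THF, 0 °C to reflux
Reagents that add atoms: none
Why: hydride reduction of the carboxylate to the C6 primary alcohol, to which the benzyl ether, the silyl ether and the isolated alkene are inert.

Step 15
Reactants: 21 diol
Product: 22 (2S)-1-[(1S,4S,5S,6S)-4-(benzyloxy)-5-hydroxy-6-(hydroxymethyl)-1,5-dimethylcyclohex-2-en-1-yl]propan-2-ol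
Conditions: Bu4NF, THF, rt
Reagents that add atoms: none
Why: fluoride-induced cleavage of the TBS ether frees the C8 hydroxyl.

Step 16
Reactants: 22 triol
Product: 23 (1R,2S,3S,6S)-3-(benzyloxy)-2-hydroxy-2,6-dimethyl-6-(2-oxopropyl)cyclohex-4-ene-1-carbaldehyde
Conditions: Dess–Martin periodinane, CH2Cl2, 0 °C to rt
Reagents that add atoms: none
Why: Dess–Martin oxidation of the primary and the secondary alcohol in one operation, while the tertiary C4–OH cannot be oxidised, C3–O is still benzylated and the near-neutral medium should leave C5 unepimerised.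

Step 17
Reactants: 23 keto aldehyde
Product: 25 3β-(benzyloxy)-4α-hydroxy-5αH-eudesma-1,6-dien-8-one, via aldol 24 (not isolated)
Conditions: piperidine, AcOH, PhMe, 60 °C
Reagents that add atoms: none
Why: intramolecular aldol condensation in which C7 of the methyl ketone adds to the C6 aldehyde (6-enolexo closure of ring B, the only ring size within reach) and water is lost to the conjugated enone, the buffered amine catalysis generating no C4 alkoxide that could trigger retro-aldol cleavage of C4–C5.

Step 18
Reactants: 25 enone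
Product: 26 3β-(benzyloxy)-4α,11-dihydroxy-5αH,7αH-eudesm-1-en-8-one
Conditions: LiBH(sBu)3 (L-Selectride), THF, −78 °C; ZnCl2; acetone, −78 to −40 °C
Reagents that add atoms: acetone, SMILES CC(C)=O
Why: reductive aldol reaction, in which conjugate hydride addition to the β-unsubstituted cyclohexenone gives the C7 enolate regiospecifically and its zinc enolate adds to acetone; the C7 centre formed here is erased in step 24.

Step 19
Reactants: 26 hydroxy ketone
Product: 27 3β,4α,11-trihydroxy-5αH,7αH-eudesman-8-one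
Conditions: H2 (1 atm), Pd/C, EtOAc–EtOH, rt
Reagents that add atoms: none
Why: catalytic hydrogenation saturates C1=C2 and hydrogenolyses the benzyl ether in one operation at a stage where no enone is present, forming no stereocentre.

Step 20
Reactants: 28 methyl angelate
Product: 29 (2Z)-2-methylbut-2-en-1-ol
Conditions: iBu2AlH, Et2O, −78 to 0 °C
Reagents that add atoms: none
Why: 1,2-reduction of the conjugated ester gives the allylic alcohol with the Z geometry intact.

Step 21
Reactants: 29 angelyl alcohol
Product: 30 [(2R,3S)-2,3-dimethyloxiran-2-yl]methanol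
Conditions: Ti(OiPr)4 (cat.), D-(−)-diethyl tartrate (cat.), tBuOOH, 4 Å molecular sieves, CH2Cl2, −20 °C
Reagents that add atoms: tert-butyl hydroperoxide, SMILES CC(C)(C)OO
Why: Sharpless asymmetric epoxidation, in which the titanium D-tartrate complex delivers oxygen to the alkene face that leads to the 2R,3S epoxy alcohol and the syn addition turns the Z alkene into the cis epoxide.

Step 22
Reactants: 30 epoxy alcohol
Product: 31 (2S,3S)-2,3-dimethyloxirane-2-carboxylic acid
Conditions: RuCl3 (cat.), NaIO4, MeCN–EtOAc–H2O, rt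
Reagents that add atoms: water, SMILES O
Why: oxidation of the primary alcohol to the acid by RuO4 made in situ, via the aldehyde hydrate, leaves the epoxide alone; the change of the C2 descriptor from R to S is only a change of priorities.

Step 23
Reactants: 31 epoxy acid; 27 triol
Product: 33 3β-[(2S,3S)-2,3-dimethyloxirane-2-carbonyloxy]-4α,11-dihydroxy-5αH,7αH-eudesman-8-one, via mixed anhydride 32 (not isolated)
Conditions: 2,4,6-Cl3C6H2COCl, Et3N, THF, rt; then 27, DMAP, PhMe, rt
Reagents that add atoms: none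
Why: Yamaguchi esterification, in which the mixed anhydride acylates only the secondary equatorial C3–OH because the two tertiary hydroxyls are too hindered, and the acid has no α-hydrogen that could epimerise.

Step 24
Reactants: 33 C3 ester
Product: 35 3β-[(2S,3S)-2,3-dimethyloxirane-2-carbonyloxy]-4α-(formyloxy)-5αH-eudesm-7(11)-en-8-one, via bis-formate 34 (not isolated)
Conditions: preformed AcOCHO, pyridine, DMAP, CH2Cl2, 0 °C to rt; then DBU, 0 °C
Reagents that add atoms: acetic formic anhydride, SMILES CC(=O)OC=O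
Why: formylation of both tertiary alcohols by the mixed anhydride (the formyl carbonyl is the more electrophilic one), after which the C11 formate, being β to the C8 ketone, is lost by E1cB elimination to the conjugated C7=C11 alkene while the C4 formate has no acidic hydrogen next to it and stays.

Step 25
Reactants: 35 isopropylidene enone
Product: 37 3β-[(2S,3S)-2,3-dimethyloxirane-2-carbonyloxy]-4α-(formyloxy)-11-hydroxy-5αH-eudesm-6-en-8-one (CNP0171909.1), via hydroperoxide 36 (not isolated)
Conditions: O2, visible light, tetraphenylporphyrin, CH2Cl2, 0 °C; then PPh3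
Reagents that add atoms: oxygen, SMILES O=O
Why: Schenck ene reaction of singlet oxygen with the s-cis enone, which abstracts hydrogen from C6 (the group geminal to the carbonyl on the α-carbon C7), binds oxygen to C11 and moves the double bond to C6=C7, followed by reduction of the hydroperoxide to the alcohol by the phosphine; no stereocentre is formed or touched.

Compound list
1 | (S)-propylene oxide | C[C@H]1CO1 | starting material
2 | ethyl propiolate | C#CC(=O)OCC | starting material
3 | ethyl (5S)-5-hydroxyhex-2-ynoate | CCOC(=O)C#CC[C@H](C)O | intermediate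
4 | ethyl (5S)-5-(tert-butyldimethylsilyloxy)hex-2-ynoate | CCOC(=O)C#CC[C@H](C)O[Si](C)(C)C(C)(C)C | intermediate
5 | ethyl (2Z,5S)-5-(tert-butyldimethylsilyloxy)-3-methylhex-2-enoate | CCOC(=O)/C=C(/C)C[C@H](C)O[Si](C)(C)C(C)(C)C | intermediate
6 | (2Z,5S)-5-(tert-butyldimethylsilyloxy)-3-methylhex-2-en-1-ol | OC/C=C(/C)C[C@H](C)O[Si](C)(C)C(C)(C)C | intermediate
7 | (2Z,5S)-5-(tert-butyldimethylsilyloxy)-3-methylhex-2-enal | O=C/C=C(/C)C[C@H](C)O[Si](C)(C)C(C)(C)C | intermediate
8 | (4R)-4-benzyl-1,3-oxazolidine-2-thione | S=C1N[C@H](Cc2ccccc2)CO1 | starting material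
9 | benzyloxyacetyl chloride | O=C(Cl)COCc1ccccc1 | starting material
10 | (4R)-4-benzyl-3-[(benzyloxy)acetyl]-1,3-oxazolidine-2-thione | O=C(COCc1ccccc1)N1C(=S)OC[C@H]1Cc1ccccc1 | intermediate
11 | (4R)-4-benzyl-3-[(2S,3S,4Z,7S)-2-(benzyloxy)-7-(tert-butyldimethylsilyloxy)-3-hydroxy-5-methyloct-4-enoyl]-1,3-oxazolidine-2-thione | S=C1OC[C@@H](Cc2ccccc2)N1C(=O)[C@@H](OCc1ccccc1)[C@@H](O)/C=C(/C)C[C@H](C)O[Si](C)(C)C(C)(C)C | intermediate
12 | (2S,3S,4Z,7S)-2-(benzyloxy)-7-(tert-butyldimethylsilyloxy)-3-hydroxy-N-methoxy-N,5-dimethyloct-4-enamide | CON(C)C(=O)[C@@H](OCc1ccccc1)[C@@H](O)/C=C(/C)C[C@H](C)O[Si](C)(C)C(C)(C)C | intermediate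
13 | (2S,3S,4Z,7S)-2-(benzyloxy)-7-(tert-butyldimethylsilyloxy)-N-methoxy-N,5-dimethyl-3-(triethylsilyloxy)oct-4-enamide | CON(C)C(=O)[C@@H](OCc1ccccc1)[C@@H](O[Si](CC)(CC)CC)/C=C(/C)C[C@H](C)O[Si](C)(C)C(C)(C)C | intermediate
14 | (3S,4S,5Z,8S)-3-(benzyloxy)-8-(tert-butyldimethylsilyloxy)-6-methyl-4-(triethylsilyloxy)non-5-en-2-one | CC(=O)[C@@H](OCc1ccccc1)[C@@H](O[Si](CC)(CC)CC)/C=C(/C)C[C@H](C)O[Si](C)(C)C(C)(C)C | intermediate
15 | ethyl (3S,4S,5S,6Z,9S)-4-(benzyloxy)-9-(tert-butyldimethylsilyloxy)-3-hydroxy-3,7-dimethyl-5-(triethylsilyloxy)dec-6-enoate | CCOC(=O)C[C@](C)(O)[C@@H](OCc1ccccc1)[C@@H](O[Si](CC)(CC)CC)/C=C(/C)C[C@H](C)O[Si](C)(C)C(C)(C)C | intermediate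
16 | ethyl (3S,4S,5S,6Z,9S)-4-(benzyloxy)-9-(tert-butyldimethylsilyloxy)-3,5-dihydroxy-3,7-dimethyldec-6-enoate | CCOC(=O)C[C@](C)(O)[C@@H](OCc1ccccc1)[C@@H](O)/C=C(/C)C[C@H](C)O[Si](C)(C)C(C)(C)C | intermediate (not isolated)
17 | (4S,5S,6S)-5-(benzyloxy)-6-[(1Z,4S)-4-(tert-butyldimethylsilyloxy)-2-methylpent-1-en-1-yl]-4-hydroxy-4-methyloxan-2-one (precursor of the key step) | O=C1C[C@](C)(O)[C@@H](OCc2ccccc2)[C@H](/C=C(/C)C[C@H](C)O[Si](C)(C)C(C)(C)C)O1 | intermediate
18 | trimethylsilyl ketene acetal of 17 carrying C4–OSiMe3 | C[Si](C)(C)OC1=C[C@](C)(O[Si](C)(C)C)[C@@H](OCc2ccccc2)[C@H](/C=C(/C)C[C@H](C)O[Si](C)(C)C(C)(C)C)O1 | intermediate (not isolated)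
19 | trimethylsilyl ester of 20 carrying C4–OSiMe3 | c1ccccc1CO[C@H]1C=C[C@](C)(C[C@H](C)O[Si](C)(C)C(C)(C)C)[C@@H](C(=O)O[Si](C)(C)C)[C@]1(C)O[Si](C)(C)C | intermediate (not isolated)
20 | (1R,2S,3S,6S)-3-(benzyloxy)-6-[(2S)-2-(tert-butyldimethylsilyloxy)propyl]-2-hydroxy-2,6-dimethylcyclohex-4-ene-1-carboxylic acid (product of the key step) | c1ccccc1CO[C@H]1C=C[C@](C)(C[C@H](C)O[Si](C)(C)C(C)(C)C)[C@@H](C(=O)O)[C@]1(C)O | intermediate
21 | [(1S,2S,3S,6S)-3-(benzyloxy)-6-[(2S)-2-(tert-butyldimethylsilyloxy)propyl]-2-hydroxy-2,6-dimethylcyclohex-4-en-1-yl]methanol | c1ccccc1CO[C@H]1C=C[C@](C)(C[C@H](C)O[Si](C)(C)C(C)(C)C)[C@@H](CO)[C@]1(C)O | intermediate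
22 | (2S)-1-[(1S,4S,5S,6S)-4-(benzyloxy)-5-hydroxy-6-(hydroxymethyl)-1,5-dimethylcyclohex-2-en-1-yl]propan-2-ol | c1ccccc1CO[C@H]1C=C[C@](C)(C[C@H](C)O)[C@@H](CO)[C@]1(C)O | intermediate
23 | (1R,2S,3S,6S)-3-(benzyloxy)-2-hydroxy-2,6-dimethyl-6-(2-oxopropyl)cyclohex-4-ene-1-carbaldehyde | c1ccccc1CO[C@H]1C=C[C@](C)(CC(C)=O)[C@@H](C=O)[C@]1(C)O | intermediate
24 | 3β-(benzyloxy)-4α,6β-dihydroxy-5αH-eudesm-1-en-8-one (C6 epimer immaterial) | c1ccccc1CO[C@H]1C=C[C@]2(C)CC(=O)C[C@@H](O)[C@H]2[C@]1(C)O | intermediate (not isolated)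
25 | 3β-(benzyloxy)-4α-hydroxy-5αH-eudesma-1,6-dien-8-one | c1ccccc1CO[C@H]1C=C[C@]2(C)CC(=O)C=C[C@H]2[C@]1(C)O | intermediate
26 | 3β-(benzyloxy)-4α,11-dihydroxy-5αH,7αH-eudesm-1-en-8-one | c1ccccc1CO[C@H]1C=C[C@]2(C)CC(=O)[C@@H](C(C)(C)O)C[C@H]2[C@]1(C)O | intermediate
27 | 3β,4α,11-trihydroxy-5αH,7αH-eudesman-8-one | O[C@H]1CC[C@]2(C)CC(=O)[C@@H](C(C)(C)O)C[C@H]2[C@]1(C)O | intermediate
28 | methyl angelate, methyl (2Z)-2-methylbut-2-enoate | C/C=C(/C)C(=O)OC | starting material
29 | (2Z)-2-methylbut-2-en-1-ol | C/C=C(/C)CO | intermediate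
30 | [(2R,3S)-2,3-dimethyloxiran-2-yl]methanol | C[C@@H]1O[C@]1(C)CO | intermediate
31 | (2S,3S)-2,3-dimethyloxirane-2-carboxylic acid | C[C@@H]1O[C@]1(C)C(=O)O | intermediate
32 | (2S,3S)-2,3-dimethyloxirane-2-carboxylic 2,4,6-trichlorobenzoic anhydride | C[C@@H]1O[C@]1(C)C(=O)OC(=O)c1c(Cl)cc(Cl)cc1Cl | intermediate (not isolated)
33 | 3β-[(2S,3S)-2,3-dimethyloxirane-2-carbonyloxy]-4α,11-dihydroxy-5αH,7αH-eudesman-8-one | C[C@@H]1O[C@]1(C)C(=O)O[C@H]1CC[C@]2(C)CC(=O)[C@@H](C(C)(C)O)C[C@H]2[C@]1(C)O | intermediate
34 | 3β-[(2S,3S)-2,3-dimethyloxirane-2-carbonyloxy]-4α,11-bis(formyloxy)-5αH,7αH-eudesman-8-one | C[C@@H]1O[C@]1(C)C(=O)O[C@H]1CC[C@]2(C)CC(=O)[C@@H](C(C)(C)OC=O)C[C@H]2[C@]1(C)OC=O | intermediate (not isolated)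
35 | 3β-[(2S,3S)-2,3-dimethyloxirane-2-carbonyloxy]-4α-(formyloxy)-5αH-eudesm-7(11)-en-8-one | C[C@@H]1O[C@]1(C)C(=O)O[C@H]1CC[C@]2(C)CC(=O)C(=C(C)C)C[C@H]2[C@]1(C)OC=O | intermediate
36 | 3β-[(2S,3S)-2,3-dimethyloxirane-2-carbonyloxy]-4α-(formyloxy)-11-hydroperoxy-5αH-eudesm-6-en-8-one | C[C@@H]1O[C@]1(C)C(=O)O[C@H]1CC[C@]2(C)CC(=O)C(C(C)(C)OO)=C[C@H]2[C@]1(C)OC=O | intermediate (not isolated)
37 | 3β-[(2S,3S)-2,3-dimethyloxirane-2-carbonyloxy]-4α-(formyloxy)-11-hydroxy-5αH-eudesm-6-en-8-one (CNP0171909.1) | C[C@@H]1O[C@]1(C)C(=O)O[C@H]1CC[C@]2(C)CC(=O)C(C(C)(C)O)=C[C@H]2[C@]1(C)OC=O | target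

Total step count: 25. Longest linear sequence: 21 steps (steps 1–5, 7–19 and 23–25).

Steps most likely to fail

Step 13. Before it is trapped, the lactone enolate may lose the C4 oxygen by β-elimination or open by retro-aldol cleavage at the alkoxide stage. The crowded ketene acetal may also decompose before the shift sets in. Fallback: protection is separated from enolisation, so that no alkoxide is ever formed and a single equivalent of a lithium amide suffices. The fallback sets out from lactone 17, which is silylated at C4–OH with N-(trimethylsilyl)imidazole to give the C4 trimethylsilyl ether F1. Internal-quench enolisation of F1 with LiN(iPr)2 and Me3SiCl in THF at −78 °C then gives ketene acetal 18. Heating and acidic work-up lead through silyl ester 19 back to the route at acid 20.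

Step 17. Under equilibrating conditions, retro-aldol cleavage of the C4–C5 bond of the β-hydroxy aldehyde, loss of the C4 hydroxyl across C4–C5 or epimerisation at C5 may outrun ring closure. Fallback: the C6–C7 bond is made under kinetic control and the dehydration is done as a separate operation. The fallback sets out from keto aldehyde 23. LiN(SiMe3)2 (2.2 equiv, THF, −78 °C) forms the methyl ketone enolate, which adds at once to the aldehyde, and aldol 24 is isolated after a cold quench. Selective sulfonylation of its secondary hydroxyl (MsCl, Et3N, CH2Cl2, −20 °C) gives the C6 mesylate F2. DBU then eliminates F2 by the E1cB path, and the route is rejoined at enone 25.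

Step 24. Acylation of the tertiary C4 hydroxyl next to the bulky C3 ester may stall, acetyl transfer may compete, or the formate may be lost during the elimination. Fallback: the C4 formate is made before the C3 ester is in place. The fallback sets out from triol 27, which is formylated at all three hydroxyls (AcOCHO, pyridine, DMAP) to the tris-formate F3. DBU removes the C11 formate by elimination to give the 3,4-bis-formate enone F4. Mild methanolysis (NaHCO3, MeOH, 0 °C) cleaves the more exposed secondary C3 formate to give the 3-hydroxy 4-formate F5. Yamaguchi esterification of F5 with acid 31 (through mixed anhydride 32) comes back to the route at 35.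

Further compounds
F1 | step 13 | (4S,5S,6S)-5-(benzyloxy)-6-[(1Z,4S)-4-(tert-butyldimethylsilyloxy)-2-methylpent-1-en-1-yl]-4-methyl-4-(trimethylsilyloxy)oxan-2-one | O=C1C[C@](C)(O[Si](C)(C)C)[C@@H](OCc2ccccc2)[C@H](/C=C(/C)C[C@H](C)O[Si](C)(C)C(C)(C)C)O1
F2 | step 17 | 3β-(benzyloxy)-4α-hydroxy-6β-(methanesulfonyloxy)-5αH-eudesm-1-en-8-one | c1ccccc1CO[C@H]1C=C[C@]2(C)CC(=O)C[C@@H](OS(C)(=O)=O)[C@H]2[C@]1(C)O
F3 | step 24 | 3β,4α,11-tris(formyloxy)-5αH,7αH-eudesman-8-one | O=CO[C@H]1CC[C@]2(C)CC(=O)[C@@H](C(C)(C)OC=O)C[C@H]2[C@]1(C)OC=O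
F4 | step 24 | 3β,4α-bis(formyloxy)-5αH-eudesm-7(11)-en-8-one | O=CO[C@H]1CC[C@]2(C)CC(=O)C(=C(C)C)C[C@H]2[C@]1(C)OC=O
F5 | step 24 | 4α-(formyloxy)-3β-hydroxy-5αH-eudesm-7(11)-en-8-one | O[C@H]1CC[C@]2(C)CC(=O)C(=C(C)C)C[C@H]2[C@]1(C)OC=O
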